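**Plan**

1. Cuts: the inter-half ester at its O–CH2 bond (gives acid 20 and spiro-epoxide 34); in each half the ring C–C bond between the CH that carries the acrylate arm and its ring neighbour (C1′–C2′ of cyclohexene ring B in 20; C5a–C9a of cyclohexane ring A in 34); the arm C=C (Wittig); the lactone C–O of ring C.
2. Enabling feature: in ring B the arm-bearing C1′ is the γ-carbon of the 2-(hydroxymethyl)acrylate, so a C1′–Cl bond is an activated allylic electrophile. C2′ (the later vinylic CH) becomes a soft nucleophile when C3′ is a ketone and C2′ carries a temporary ester carbon. Ring A shows the same pattern, with that ester carbon kept as the lactone C=O.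
3. Forward: limonene → ring C=C cleavage to an open-chain keto aldehyde (isopropyl stereocentre kept) → β-keto ester → α-chlorination/Wittig → six-membered ring closure by intramolecular SN2 C-alkylation, in both enantiomeric series (ring B in step 6, ring A in step 16).
4. Acyl half: ketone → exocyclic methylene; bromo-β-lactonisation and loss of CO2 put the double bond at C2′=C3′, remove the helper carbon and leave CH2Br → CH2OH. Lactone half: acylketene lactonisation closes ring C (step 18), then methylenation and epoxidation.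
5. Union: the carboxylate of 20 opens epoxide 34 at CH2 (step 21); the last step frees the acid.
6. Stereochemistry: isopropyl centres from (R)- and (S)-limonene; arm-bearing centres from catalyst-controlled α-chlorination, read out with inversion (cis in ring B, trans in ring A); lactone α-carbon by equilibration; tertiary carbinol by equatorial oxygen transfer; alkene geometry from the stabilised-ylide Wittig and ring C.

Key step: step 6

Assumption: the (5R)-5-benzyl-2,2,3-trimethylimidazolidin-4-one salt is taken to give the 7R α-chloro aldehyde (chlorine delivered to the enamine face remote from the benzyl group); if the sense proves opposite, its enantiomer is used in steps 5 and 15.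

**Route**

Step 1
Reactants: 1 tert-butyl (triphenylphosphoranylidene)acetate; 2 (chloromethoxy)tri(propan-2-yl)silane
Product: 4 tert-butyl 3-[(triisopropylsilyl)oxy]-2-(triphenylphosphoranylidene)propanoate, via phosphonium chloride 3 (not isolated)
Conditions: CH2Cl2, 0 °C → rt; then 1 M aq NaOH
Reagents that add atoms: none
Why: The ester-stabilised ylide should be C-alkylated by the reactive α-chloro ether (SN2 at the chloromethyl carbon) and the phosphonium salt deprotonated by aqueous NaOH to the new α-substituted stabilised ylide (alkylation of a stabilised phosphorane).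

Step 2
Reactants: 5 (R)-(+)-limonene
Product: 6 (R)-p-menth-1-ene [(4R)-1-methyl-4-(propan-2-yl)cyclohex-1-ene]
Conditions: H2 (1 atm), RhCl(PPh3)3 (1 mol%), toluene, rt
Reagents that add atoms: none
Why: Homogeneous hydrogenation with RhCl(PPh3)3 reduces the 1,1-disubstituted isopropenyl alkene much faster than the trisubstituted ring alkene and does not touch the stereocentre (chemoselective alkene hydrogenation).

Step 3
Reactants: 6 (R)-p-menth-1-ene
Product: 8 (5R)-5-(2,2-dimethoxyethyl)-6-methylheptan-2-one, via keto aldehyde 7 (not isolated)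
Conditions: O3, CH2Cl2/MeOH, −78 °C; Me2S, rt; then HC(OMe)3, TsOH (cat.), MeOH, 0 °C
Reagents that add atoms: ozone, [O-][O+]=O; trimethyl orthoformate, COC(OC)OC
Why: Ozonolysis with reductive work-up cleaves the ring alkene to keto aldehyde 7 without touching the stereocentre, and acid-catalysed acetalisation at 0 °C should take the aldehyde much faster than the methyl ketone (ozonolysis; chemoselective acetal formation).

Step 4
Reactants: 8 (5R)-5-(2,2-dimethoxyethyl)-6-methylheptan-2-one
Product: 10 tert-butyl (6R)-3,8-dioxo-6-(propan-2-yl)octanoate, via acetal 9 (not isolated)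
Conditions: LiN(SiMe3)2 (2.2 equiv), THF, −78 °C; Boc2O, −78 → 0 °C; NH4Cl work-up; then PPTS, acetone/H2O, 50 °C
Reagents that add atoms: di-tert-butyl dicarbonate, CC(C)(C)OC(=O)OC(=O)OC(C)(C)C; water, O
Why: Kinetic deprotonation of the methyl ketone at CH3 and C-acylation of the lithium enolate by Boc2O (crossed Claisen-type acylation, the second equivalent of base holding the product as its enolate) should give the β-keto ester, and PPTS in wet acetone then unmasks the aldehyde without harming the tert-butyl ester.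

Step 5
Reactants: 10 tert-butyl (6R)-3,8-dioxo-6-(propan-2-yl)octanoate; 4 tert-butyl 3-[(triisopropylsilyl)oxy]-2-(triphenylphosphoranylidene)propanoate
Product: 12 di-tert-butyl (2E,4R,5S)-4-chloro-8-oxo-5-(propan-2-yl)-2-{[(triisopropylsilyl)oxy]methyl}dec-2-enedioate, via chloro aldehyde 11 (not isolated)
Conditions: (5R)-5-benzyl-2,2,3-trimethylimidazolidin-4-one·TFA (10 mol%), 2,3,4,5,6,6-hexachlorocyclohexa-2,4-dien-1-one (1.2 equiv), acetone, −30 °C; cold filtration through silica; then 4 (1.5 equiv), CH2Cl2, 0 °C → rt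
Reagents that add atoms: 2,3,4,5,6,6-hexachlorocyclohexa-2,4-dien-1-one, O=C1C(Cl)=C(Cl)C(Cl)=C(Cl)C1(Cl)Cl
Why: Enamine catalysis by the hindered imidazolidinone (only the aldehyde condenses with it) should deliver electrophilic chlorine to one enamine face and set the C–Cl stereocentre under catalyst control, and the labile α-chloro aldehyde 11 is trapped at once by Wittig olefination with stabilised ylide 4, which should give the E-enoate (ester trans to the chain).

Step 6
Reactants: 12 di-tert-butyl (2E,4R,5S)-4-chloro-8-oxo-5-(propan-2-yl)-2-{[(triisopropylsilyl)oxy]methyl}dec-2-enedioate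
Product: 13 tert-butyl (5S,6S)-6-[(1E)-3-tert-butoxy-3-oxo-2-{[(triisopropylsilyl)oxy]methyl}prop-1-en-1-yl]-2-oxo-5-(propan-2-yl)cyclohexane-1-carboxylate (arm cis to isopropyl; C1 epimers and enol)
Conditions: K2CO3 (3 equiv), acetone (0.02 M), rt → 40 °C
Reagents that add atoms: none
Why: K2CO3 should deprotonate only the β-keto ester (far more acidic than any other C–H), and the potassium enolate attacks the secondary allylic C–Cl carbon from the rear in an intramolecular SN2 C-alkylation. The closest known reaction type is the base-mediated cyclisation of ω-halo β-keto esters to 2-oxocycloalkanecarboxylates. The cyclohexanone ring (the future ring B) closes in the 6-(enolendo)-exo-tet mode. The new ring stereocentre carrying the acrylate arm forms with inversion of the C–Cl centre set in step 5, which places the arm cis to the isopropyl group fixed by limonene; the ester-bearing carbon stays epimerisable and is destroyed in step 9. The step needs C- over O-alkylation (the O-path would give a six-membered enol ether), SN2 over SN2′ and conjugate addition, and no chloride-exchange epimerisation before closure. These should be secured by the soft potassium enolate in acetone, the activation of C–Cl as the γ-position of the acrylate, the fully substituted enoate α-carbon (SN2′ would need an eight-membered ring and a quaternary centre, conjugate addition a seven-membered ring), and high dilution over insoluble carbonate.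

Step 7
Reactants: 13 cyclic β-keto ester (above)
Product: 14 tert-butyl (5S,6S)-6-[(1E)-3-tert-butoxy-3-oxo-2-{[(triisopropylsilyl)oxy]methyl}prop-1-en-1-yl]-2-methylidene-5-(propan-2-yl)cyclohexane-1-carboxylate (C1 epimers)
Conditions: Zn, CH2Br2, TiCl4 (preformed Takai–Lombardo reagent), THF/CH2Cl2, 0 °C → rt
Reagents that add atoms: dibromomethane, BrCBr
Why: Takai–Lombardo methylenation: the non-basic gem-dimetallic CH2 reagent adds to the ketone and passes its oxygen to titanium, so the enolisable β-keto ester should be methylenated without deprotonation or epimerisation of the ring stereocentres and without attack on the esters.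

Step 8
Reactants: 14 methylidene diester (above)
Product: 15 (5S,6S)-6-[(1E)-2-carboxy-3-{[(triisopropylsilyl)oxy]}prop-1-en-1-yl]-2-methylidene-5-(propan-2-yl)cyclohexane-1-carboxylic acid (C1 epimers)
Conditions: TMSOTf (5 equiv), 2,6-lutidine (7 equiv), CH2Cl2, 0 °C → rt; aq KHSO4
Reagents that add atoms: none
Why: TMSOTf silylates both ester carbonyl groups and releases the tert-butyl cations as isobutene (2,6-lutidine takes the proton), the silyl esters being hydrolysed on work-up; the TIPS ether and both alkenes should be inert to this non-protic tert-butyl ester cleavage.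

Step 9
Reactants: 15 diacid (above)
Product: 17 (2E)-3-[(1S,6S)-3-(bromomethyl)-6-(propan-2-yl)cyclohex-2-en-1-yl]-2-{[(triisopropylsilyl)oxy]methyl}prop-2-enoic acid, via bromo β-lactone 16 (not isolated)
Conditions: Br2 (1.05 equiv), NaHCO3, H2O/CH2Cl2, 0 °C; acidify, extract; then toluene, 100 °C
Reagents that add atoms: bromine, BrBr
Why: Bromolactonisation: the bromonium ion of the electron-rich 1,1-disubstituted alkene is opened 4-exo at its tertiary carbon by the neighbouring ring carboxylate to give the cis-fused β-lactone 16 whatever the configuration of the carboxyl-bearing carbon, and thermal [2+2] cycloreversion then expels CO2 so that the ring double bond can only lie between the former carboxyl-bearing carbon and the carbon bearing CH2Br.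

Step 10
Reactants: 17 allylic bromide (above)
Product: 19 (2E)-3-[(1R,6S)-3-(hydroxymethyl)-6-(propan-2-yl)cyclohex-2-en-1-yl]-2-{[(triisopropylsilyl)oxy]methyl}prop-2-enoic acid, via acetate 18 (not isolated)
Conditions: CsOAc (5 equiv), DMF, rt; then K2CO3, MeOH, rt; aq KHSO4
Reagents that add atoms: caesium acetate, CC(=O)[O-].[Cs+]
Why: SN2 displacement of the primary allylic bromide by acetate followed by base-mediated methanolysis of the acetate should give the allylic alcohol without allylic transposition.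

Step 11
Reactants: 19 silyl ether hydroxy acid (above)
Product: 20 (2E)-2-(hydroxymethyl)-3-[(1R,6S)-3-(hydroxymethyl)-6-(propan-2-yl)cyclohex-2-en-1-yl]prop-2-enoic acid
Conditions: HF·pyridine, THF, 0 °C → rt
Reagents that add atoms: none
Why: Fluoride-mediated desilylation of the primary TIPS ether under buffered, weakly acidic conditions that should leave the skipped diene and the acid untouched.

Step 12
Reactants: 21 (S)-(−)-limonene
Product: 22 (S)-p-menth-1-ene
Conditions: H2 (1 atm), RhCl(PPh3)3 (1 mol%), toluene, rt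
Reagents that add atoms: none
Why: As step 2 on the enantiomer: chemoselective hydrogenation of the isopropenyl alkene.

Step 13
Reactants: 22 (S)-p-menth-1-ene
Product: 24 (5S)-5-(2,2-dimethoxyethyl)-6-methylheptan-2-one, via keto aldehyde 23 (not isolated)
Conditions: O3, CH2Cl2/MeOH, −78 °C; Me2S, rt; then HC(OMe)3, TsOH (cat.), MeOH, 0 °C
Reagents that add atoms: ozone, [O-][O+]=O; trimethyl orthoformate, COC(OC)OC
Why: As step 3 on the enantiomer: ozonolysis followed by aldehyde-selective acetal formation.

Step 14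
Reactants: 24 (5S)-5-(2,2-dimethoxyethyl)-6-methylheptan-2-one
Product: 26 tert-butyl (6S)-3,8-dioxo-6-(propan-2-yl)octanoate, via acetal 25 (not isolated)
Conditions: LiN(SiMe3)2 (2.2 equiv), THF, −78 °C; Boc2O, −78 → 0 °C; NH4Cl work-up; then PPTS, acetone/H2O, 50 °C
Reagents that add atoms: di-tert-butyl dicarbonate, CC(C)(C)OC(=O)OC(=O)OC(C)(C)C; water, O
Why: As step 4 on the enantiomer: kinetic enolate C-acylation (crossed Claisen-type) followed by mild acetal hydrolysis.

Step 15
Reactants: 26 tert-butyl (6S)-3,8-dioxo-6-(propan-2-yl)octanoate; 4 tert-butyl 3-[(triisopropylsilyl)oxy]-2-(triphenylphosphoranylidene)propanoate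
Product: 28 di-tert-butyl (2E,4R,5R)-4-chloro-8-oxo-5-(propan-2-yl)-2-{[(triisopropylsilyl)oxy]methyl}dec-2-enedioate, via chloro aldehyde 27 (not isolated)
Conditions: (5R)-5-benzyl-2,2,3-trimethylimidazolidin-4-one·TFA (10 mol%), 2,3,4,5,6,6-hexachlorocyclohexa-2,4-dien-1-one (1.2 equiv), acetone, −30 °C; cold filtration through silica; then 4 (1.5 equiv), CH2Cl2, 0 °C → rt
Reagents that add atoms: 2,3,4,5,6,6-hexachlorocyclohexa-2,4-dien-1-one, O=C1C(Cl)=C(Cl)C(Cl)=C(Cl)C1(Cl)Cl
Why: As step 5: the same catalyst enantiomer should set the same absolute configuration at the C–Cl carbon next to the now enantiomeric isopropyl centre (enamine-catalysed α-chlorination, then E-selective Wittig olefination).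

Step 16
Reactants: 28 di-tert-butyl (2E,4R,5R)-chloro enoate (above)
Product: 29 tert-butyl (1S,5R,6S)-6-[(1E)-3-tert-butoxy-3-oxo-2-{[(triisopropylsilyl)oxy]methyl}prop-1-en-1-yl]-2-oxo-5-(propan-2-yl)cyclohexane-1-carboxylate (all-trans)
Conditions: K2CO3 (3 equiv), acetone (0.02 M), rt → 40 °C
Reagents that add atoms: none
Why: The same SN2 C-alkylation of the β-keto ester potassium enolate (6-(enolendo)-exo-tet) as in step 6: inversion of the (4R) C–Cl centre next to the (5R) isopropyl centre should now place the arm trans to isopropyl, and the acidic ester-bearing carbon equilibrates to the all-equatorial (1S) epimer.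

Step 17
Reactants: 29 cyclic β-keto ester (above)
Product: 30 tert-butyl (1S,5R,6S)-6-[(1E)-3-tert-butoxy-2-(hydroxymethyl)-3-oxoprop-1-en-1-yl]-2-oxo-5-(propan-2-yl)cyclohexane-1-carboxylate
Conditions: HF·pyridine, THF, 0 °C → rt
Reagents that add atoms: none
Why: Fluoride-mediated cleavage of the primary TIPS ether; the tert-butyl esters and the β-keto ester should survive the buffered conditions.

Step 18
Reactants: 30 hydroxy β-keto ester (above)
Product: 32 tert-butyl (5aS,6R,9aS)-1,9-dioxo-6-(propan-2-yl)-1,3,5a,6,7,8,9,9a-octahydro-2-benzoxepine-4-carboxylate, via acylketene 31 (not isolated)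
Conditions: toluene (0.005 M), 110 °C
Reagents that add atoms: none
Why: Thermolysis of the tert-butyl β-keto ester expels tert-butanol to give acylketene 31, which should be captured intramolecularly by the allylic hydroxyl held cis to the ring by the E-alkene, closing the seven-membered β-keto lactone (ring C); the lactone α-carbon re-forms under thermodynamic control in the trans ring fusion (acylketene lactonisation).

Step 19
Reactants: 32 β-keto lactone (above)
Product: 33 tert-butyl (5aS,6R,9aS)-9-methylidene-1-oxo-6-(propan-2-yl)-1,3,5a,6,7,8,9,9a-octahydro-2-benzoxepine-4-carboxylate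
Conditions: Zn, CH2Br2, TiCl4 (preformed Takai–Lombardo reagent), THF/CH2Cl2, 0 °C → rt
Reagents that add atoms: dibromomethane, BrCBr
Why: Takai–Lombardo methylenation as in step 7: the non-basic reagent should convert the enolisable ketone into the exocyclic alkene without epimerising the lactone α-carbon or opening the allylic lactone.

Step 20
Reactants: 33 methylidene lactone (above)
Product: 34 spiro-epoxide of 33 at C9 (9S; oxirane oxygen equatorial and trans to the lactone carbonyl on C9a, oxirane CH2 axial)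
Conditions: Cl3CCN, 30% H2O2, K2HPO4, CH2Cl2, 0 °C → rt
Reagents that add atoms: hydrogen peroxide, OO
Why: Payne-type epoxidation by the peroxyimidic acid formed from Cl3CCN and H2O2: the bulky oxidant is expected to approach the exocyclic methylene from the equatorial direction, placing the oxirane oxygen equatorial and the CH2 axial as the target requires, while the electron-poor ring C alkene is not epoxidised.

Step 21
Reactants: 34 spiro-epoxide (above); 20 (2E)-2-(hydroxymethyl)-3-[(1R,6S)-3-(hydroxymethyl)-6-(propan-2-yl)cyclohex-2-en-1-yl]prop-2-enoic acid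
Product: 35 tert-butyl ester of the target (ester at the ring C carboxyl)
Conditions: Cs2CO3 (0.2 equiv), DMF, 60 °C
Reagents that add atoms: none
Why: The caesium carboxylate of 20 should open the 2,2-disubstituted epoxide by SN2 attack at its CH2 carbon, which leaves the tertiary C–O bond and hence the carbinol configuration untouched and releases the tertiary alcohol; the free hydroxyl groups are far less nucleophilic than the carboxylate and the weak base should not enolise the lactone (epoxide opening by a carboxylate).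

Step 22
Reactants: 35 tert-butyl ester of the target
Product: 36 target CNP0361406.5
Conditions: TMSOTf (6 equiv), 2,6-lutidine (8 equiv), CH2Cl2, −20 → 0 °C; then MeOH, aq citric acid
Reagents that add atoms: none
Why: TMSOTf-mediated tert-butyl ester cleavage as in step 8 (hydroxyl groups are silylated transiently and freed in the mildly acidic methanolic work-up), chosen because the allylic lactone and the inter-half ester would not tolerate basic, nucleophilic or palladium-based deprotection.

**Compound list**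

1 | tert-butyl (triphenylphosphoranylidene)acetate | CC(C)(C)OC(=O)C=P(c1ccccc1)(c1ccccc1)c1ccccc1 | starting material
2 | (chloromethoxy)tri(propan-2-yl)silane | ClCO[Si](C(C)C)(C(C)C)C(C)C | starting material
3 | [1-tert-butoxy-1-oxo-3-(triisopropylsilyloxy)propan-2-yl]triphenylphosphonium chloride | CC(C)(C)OC(=O)C(CO[Si](C(C)C)(C(C)C)C(C)C)[P+](c1ccccc1)(c1ccccc1)c1ccccc1.[Cl-] | intermediate
4 | tert-butyl 3-[(triisopropylsilyl)oxy]-2-(triphenylphosphoranylidene)propanoate | CC(C)(C)OC(=O)C(CO[Si](C(C)C)(C(C)C)C(C)C)=P(c1ccccc1)(c1ccccc1)c1ccccc1 | intermediate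
5 | (R)-(+)-limonene | CC1=CC[C@@H](CC1)C(C)=C | starting material
6 | (R)-p-menth-1-ene | CC1=CC[C@@H](CC1)C(C)C | intermediate
7 | (3R)-6-oxo-3-(propan-2-yl)heptanal | CC(=O)CC[C@H](CC=O)C(C)C | intermediate
8 | (5R)-5-(2,2-dimethoxyethyl)-6-methylheptan-2-one | COC(OC)C[C@@H](CCC(C)=O)C(C)C | intermediate
9 | tert-butyl (6R)-8,8-dimethoxy-3-oxo-6-(propan-2-yl)octanoate | COC(OC)C[C@@H](CCC(=O)CC(=O)OC(C)(C)C)C(C)C | intermediate
10 | tert-butyl (6R)-3,8-dioxo-6-(propan-2-yl)octanoate | CC(C)(C)OC(=O)CC(=O)CC[C@H](CC=O)C(C)C | intermediate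
11 | tert-butyl (6S,7R)-7-chloro-3,8-dioxo-6-(propan-2-yl)octanoate | CC(C)(C)OC(=O)CC(=O)CC[C@@H](C(C)C)[C@@H](Cl)C=O | intermediate
12 | di-tert-butyl (2E,4R,5S)-4-chloro-8-oxo-5-(propan-2-yl)-2-{[(triisopropylsilyl)oxy]methyl}dec-2-enedioate | CC(C)(C)OC(=O)CC(=O)CC[C@@H](C(C)C)[C@@H](Cl)/C=C(\CO[Si](C(C)C)(C(C)C)C(C)C)C(=O)OC(C)(C)C | intermediate
13 | tert-butyl (5S,6S)-6-[(1E)-3-tert-butoxy-3-oxo-2-{[(triisopropylsilyl)oxy]methyl}prop-1-en-1-yl]-2-oxo-5-(propan-2-yl)cyclohexane-1-carboxylate (C1 epimers) | CC(C)(C)OC(=O)C1C(=O)CC[C@@H](C(C)C)[C@H]1/C=C(\CO[Si](C(C)C)(C(C)C)C(C)C)C(=O)OC(C)(C)C | intermediate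
14 | tert-butyl (5S,6S)-6-[(1E)-3-tert-butoxy-3-oxo-2-{[(triisopropylsilyl)oxy]methyl}prop-1-en-1-yl]-2-methylidene-5-(propan-2-yl)cyclohexane-1-carboxylate (C1 epimers) | CC(C)(C)OC(=O)C1C(=C)CC[C@@H](C(C)C)[C@H]1/C=C(\CO[Si](C(C)C)(C(C)C)C(C)C)C(=O)OC(C)(C)C | intermediate
15 | (5S,6S)-6-[(1E)-2-carboxy-3-{[(triisopropylsilyl)oxy]}prop-1-en-1-yl]-2-methylidene-5-(propan-2-yl)cyclohexane-1-carboxylic acid (C1 epimers) | OC(=O)C1C(=C)CC[C@@H](C(C)C)[C@H]1/C=C(\CO[Si](C(C)C)(C(C)C)C(C)C)C(=O)O | intermediate
16 | (2E)-3-[6-(bromomethyl)-8-oxo-3-(propan-2-yl)-7-oxabicyclo[4.2.0]octan-2-yl]-2-{[(triisopropylsilyl)oxy]methyl}prop-2-enoic acid (cis-fused β-lactone; arm and isopropyl cis as in 15) | BrCC12CC[C@@H](C(C)C)[C@@H](/C=C(\CO[Si](C(C)C)(C(C)C)C(C)C)C(=O)O)C1C(=O)O2 | intermediate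
17 | (2E)-3-[(1S,6S)-3-(bromomethyl)-6-(propan-2-yl)cyclohex-2-en-1-yl]-2-{[(triisopropylsilyl)oxy]methyl}prop-2-enoic acid | BrCC1=C[C@H](/C=C(\CO[Si](C(C)C)(C(C)C)C(C)C)C(=O)O)[C@H](C(C)C)CC1 | intermediate
18 | (2E)-3-[(1R,6S)-3-(acetoxymethyl)-6-(propan-2-yl)cyclohex-2-en-1-yl]-2-{[(triisopropylsilyl)oxy]methyl}prop-2-enoic acid | CC(=O)OCC1=C[C@H](/C=C(\CO[Si](C(C)C)(C(C)C)C(C)C)C(=O)O)[C@H](C(C)C)CC1 | intermediate
19 | (2E)-3-[(1R,6S)-3-(hydroxymethyl)-6-(propan-2-yl)cyclohex-2-en-1-yl]-2-{[(triisopropylsilyl)oxy]methyl}prop-2-enoic acid | OCC1=C[C@H](/C=C(\CO[Si](C(C)C)(C(C)C)C(C)C)C(=O)O)[C@H](C(C)C)CC1 | intermediate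
20 | (2E)-2-(hydroxymethyl)-3-[(1R,6S)-3-(hydroxymethyl)-6-(propan-2-yl)cyclohex-2-en-1-yl]prop-2-enoic acid | OCC1=C[C@H](/C=C(\CO)C(=O)O)[C@H](C(C)C)CC1 | intermediate
21 | (S)-(−)-limonene | CC1=CC[C@H](CC1)C(C)=C | starting material
22 | (S)-p-menth-1-ene | CC1=CC[C@H](CC1)C(C)C | intermediate
23 | (3S)-6-oxo-3-(propan-2-yl)heptanal | CC(=O)CC[C@@H](CC=O)C(C)C | intermediate
24 | (5S)-5-(2,2-dimethoxyethyl)-6-methylheptan-2-one | COC(OC)C[C@H](CCC(C)=O)C(C)C | intermediate
25 | tert-butyl (6S)-8,8-dimethoxy-3-oxo-6-(propan-2-yl)octanoate | COC(OC)C[C@H](CCC(=O)CC(=O)OC(C)(C)C)C(C)C | intermediate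
26 | tert-butyl (6S)-3,8-dioxo-6-(propan-2-yl)octanoate | CC(C)(C)OC(=O)CC(=O)CC[C@@H](CC=O)C(C)C | intermediate
27 | tert-butyl (6R,7R)-7-chloro-3,8-dioxo-6-(propan-2-yl)octanoate | CC(C)(C)OC(=O)CC(=O)CC[C@H](C(C)C)[C@@H](Cl)C=O | intermediate
28 | di-tert-butyl (2E,4R,5R)-4-chloro-8-oxo-5-(propan-2-yl)-2-{[(triisopropylsilyl)oxy]methyl}dec-2-enedioate | CC(C)(C)OC(=O)CC(=O)CC[C@H](C(C)C)[C@@H](Cl)/C=C(\CO[Si](C(C)C)(C(C)C)C(C)C)C(=O)OC(C)(C)C | intermediate
29 | tert-butyl (1S,5R,6S)-6-[(1E)-3-tert-butoxy-3-oxo-2-{[(triisopropylsilyl)oxy]methyl}prop-1-en-1-yl]-2-oxo-5-(propan-2-yl)cyclohexane-1-carboxylate | CC(C)(C)OC(=O)[C@@H]1C(=O)CC[C@H](C(C)C)[C@H]1/C=C(\CO[Si](C(C)C)(C(C)C)C(C)C)C(=O)OC(C)(C)C | intermediate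
30 | tert-butyl (1S,5R,6S)-6-[(1E)-3-tert-butoxy-2-(hydroxymethyl)-3-oxoprop-1-en-1-yl]-2-oxo-5-(propan-2-yl)cyclohexane-1-carboxylate | CC(C)(C)OC(=O)[C@@H]1C(=O)CC[C@H](C(C)C)[C@H]1/C=C(\CO)C(=O)OC(C)(C)C | intermediate
31 | tert-butyl (2E)-2-(hydroxymethyl)-3-[3-oxo-2-(oxomethylidene)-6-(propan-2-yl)cyclohexyl]prop-2-enoate (acylketene; ring stereocentres as in 30) | O=C=C1C(=O)CC[C@H](C(C)C)[C@H]1/C=C(\CO)C(=O)OC(C)(C)C | intermediate
32 | tert-butyl (5aS,6R,9aS)-1,9-dioxo-6-(propan-2-yl)-1,3,5a,6,7,8,9,9a-octahydro-2-benzoxepine-4-carboxylate | CC(C)[C@H]1CCC(=O)[C@H]2C(=O)OCC(C(=O)OC(C)(C)C)=C[C@H]12 | intermediate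
33 | tert-butyl (5aS,6R,9aS)-9-methylidene-1-oxo-6-(propan-2-yl)-1,3,5a,6,7,8,9,9a-octahydro-2-benzoxepine-4-carboxylate | CC(C)[C@H]1CCC(=C)[C@H]2C(=O)OCC(C(=O)OC(C)(C)C)=C[C@H]12 | intermediate
34 | spiro-epoxide of 33 at C9 (5aS,6R,9S,9aS; oxirane oxygen trans to the lactone carbonyl) | CC(C)[C@H]1CC[C@@]3(CO3)[C@H]2C(=O)OCC(C(=O)OC(C)(C)C)=C[C@H]12 | intermediate
35 | tert-butyl ester of the target (ring C carboxyl as tert-butyl ester) | CC(C)[C@H]1CC[C@@](O)(COC(=O)/C(=C/[C@H]2C=C(CO)CC[C@H]2C(C)C)CO)[C@H]2C(=O)OCC(C(=O)OC(C)(C)C)=C[C@H]12 | intermediate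
36 | CNP0361406.5 | CC(C)[C@H]1CC[C@@](O)(COC(=O)/C(=C/[C@H]2C=C(CO)CC[C@H]2C(C)C)CO)[C@H]2C(=O)OCC(C(=O)O)=C[C@H]12 | target

**Totals and risks**

Total step count: 22. Longest linear sequence: 12 steps (5 → 20 by steps 2–11, then steps 21 and 22).

Steps most likely to fail:

Step 5 (its twin, step 15, shares the risk). What may go wrong: electrophilic chlorination of the β-keto ester methylene in competition with the aldehyde enamine, and loss of configuration of the α-chloro aldehyde during the slow olefination by the α-branched ylide. Fallback (oxygen in place of chlorine): from 10, L-proline-catalysed α-aminoxylation with nitrosobenzene (CHCl3, 0 °C) would give tert-butyl (6S,7R)-7-(anilinooxy)-3,8-dioxo-6-(propan-2-yl)octanoate F1, used without isolation in the Wittig reaction with 4 to give di-tert-butyl (2E,4R,5S)-4-(anilinooxy)-8-oxo-5-(propan-2-yl)-2-{[(triisopropylsilyl)oxy]methyl}dec-2-enedioate F2. Zn/AcOH would cleave the N–O bond to the corresponding 4-hydroxy enoate F3, and MsCl/Et3N would give the 4-mesyloxy enoate F4. F4 would be closed under the conditions of step 6 (K2CO3, acetone) with the same inversion, coming back to the route at 13.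

Step 6 (its twin, step 16, shares the risk). What may go wrong: O-alkylation of the enolate to a six-membered enol ether, and erosion of the C–Cl configuration by chloride exchange before ring closure. Fallback (transition-metal catalysis with the opposite stereochemical course): from 10, chlorination with the enantiomeric (5S) catalyst would give tert-butyl (6S,7S)-7-chloro-3,8-dioxo-6-(propan-2-yl)octanoate F5 (not isolated) and, with 4, di-tert-butyl (2E,4S,5S)-4-chloro-8-oxo-5-(propan-2-yl)-2-{[(triisopropylsilyl)oxy]methyl}dec-2-enedioate F6. Pd(PPh3)4 (zerovalent palladium, 5 mol%) and K2CO3 in THF would ionise the allylic chloride with inversion, and the soft enolate would attack the allyl complex at carbon on the face opposite to palladium. This Tsuji–Trost C-alkylation with net retention returns to the route at 13.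

Step 20. What may go wrong: poor facial selectivity of oxygen transfer to the exocyclic alkene, giving mainly the epoxide with axial oxygen. Fallback: from 33, OsO4 (cat.)/NMO dihydroxylation (a bulkier reagent with a well-established equatorial approach) would give tert-butyl (5aS,6R,9S,9aS)-9-hydroxy-9-(hydroxymethyl)-1-oxo-6-(propan-2-yl)-1,3,5a,6,7,8,9,9a-octahydro-2-benzoxepine-4-carboxylate F7. F7 would be used at once (to forestall attack of the primary hydroxyl on the lactone) in a PPh3/DIAD cyclodehydration (Mitsunobu conditions, primary hydroxyl activated, tertiary oxygen retained), coming back to the route at 34.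

**Further compounds**

F1 | step 5 | tert-butyl (6S,7R)-7-(anilinooxy)-3,8-dioxo-6-(propan-2-yl)octanoate | CC(C)(C)OC(=O)CC(=O)CC[C@@H](C(C)C)[C@@H](ONc1ccccc1)C=O
F2 | step 5 | di-tert-butyl (2E,4R,5S)-4-(anilinooxy)-8-oxo-5-(propan-2-yl)-2-{[(triisopropylsilyl)oxy]methyl}dec-2-enedioate | CC(C)(C)OC(=O)CC(=O)CC[C@@H](C(C)C)[C@@H](ONc1ccccc1)/C=C(\CO[Si](C(C)C)(C(C)C)C(C)C)C(=O)OC(C)(C)C
F3 | step 5 | di-tert-butyl (2E,4R,5S)-4-hydroxy-8-oxo-5-(propan-2-yl)-2-{[(triisopropylsilyl)oxy]methyl}dec-2-enedioate | CC(C)(C)OC(=O)CC(=O)CC[C@@H](C(C)C)[C@@H](O)/C=C(\CO[Si](C(C)C)(C(C)C)C(C)C)C(=O)OC(C)(C)C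
F4 | step 5 | di-tert-butyl (2E,4R,5S)-4-[(methanesulfonyl)oxy]-8-oxo-5-(propan-2-yl)-2-{[(triisopropylsilyl)oxy]methyl}dec-2-enedioate | CC(C)(C)OC(=O)CC(=O)CC[C@@H](C(C)C)[C@@H](OS(C)(=O)=O)/C=C(\CO[Si](C(C)C)(C(C)C)C(C)C)C(=O)OC(C)(C)C
F5 | step 6 | tert-butyl (6S,7S)-7-chloro-3,8-dioxo-6-(propan-2-yl)octanoate | CC(C)(C)OC(=O)CC(=O)CC[C@@H](C(C)C)[C@H](Cl)C=O
F6 | step 6 | di-tert-butyl (2E,4S,5S)-4-chloro-8-oxo-5-(propan-2-yl)-2-{[(triisopropylsilyl)oxy]methyl}dec-2-enedioate | CC(C)(C)OC(=O)CC(=O)CC[C@@H](C(C)C)[C@H](Cl)/C=C(\CO[Si](C(C)C)(C(C)C)C(C)C)C(=O)OC(C)(C)C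
F7 | step 20 | tert-butyl (5aS,6R,9S,9aS)-9-hydroxy-9-(hydroxymethyl)-1-oxo-6-(propan-2-yl)-1,3,5a,6,7,8,9,9a-octahydro-2-benzoxepine-4-carboxylate | CC(C)[C@H]1CC[C@@](O)(CO)[C@H]2C(=O)OCC(C(=O)OC(C)(C)C)=C[C@H]12
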